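Ring numbering used throughout: C1 ketone carbon, C2 the carbon bearing CH2CO2Me, C3 the vinylic CH, C4 the carbinol carbon, C5 the carbon bearing the tetraprenyl chain, C6 the ring CH2; chain carbons are primed.
Enabling feature: on the cyclohexene ring the C4 oxygen is cis to the carbon arm on C5 and lies 1,4 to the C1 oxygen across the C2=C3 alkene. This is what a 1,4-dioxidation of a cyclohexa-1,3-diene leaves when an acetic acid arm on C5 delivers its own oxygen to C4.
Cuts: C2–CH2CO2Me (zinc enolate coupling with a 2-iodoenone); chain C4'–C5' (allyl sulfone alkylation) and C2'=C3' (Wittig on a lactol); C4–O and C1–O together (lactone-tethered palladium 1,4-oxidation); C5–arm (allylic alkylation of a meso diacetate).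
Forward: cyclohexa-1,3-diene, meso diacetate, malonate desymmetrisation, diene acid, cis-fused acetoxy γ-lactone (the only ring formed; it is opened again), lactol, Wittig, farnesyl sulfone coupling, C1 ketone, iodination, coupling, desilylation.
Stereochemistry: C5 from the ligand-controlled allylic alkylation; C4 relayed from C5 by the cis ring fusion of the lactone; the 2'E alkene from the stabilised ylide, the other chain alkenes from (2E,6E)-farnesol; the C1 centre is transient.

Key step: step 6

Assumption: the (S,S)-configured diphosphine is taken to steer ionisation to the acetate on the (R)-configured carbon of meso diacetate 2; if the sense of induction is the reverse, the equally available (R,R)-ligand is used and nothing else changes.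

Step 1
Reactants: 1 cyclohexa-1,3-diene
Product: 2 cis-cyclohex-2-ene-1,4-diyl diacetate (meso)
Conditions: Pd(OAc)2 (5 mol%), LiCl (cat.), LiOAc, p-benzoquinone, AcOH, rt
Reagents that add atoms: acetic acid, CC(=O)O
Why: Palladium-catalysed 1,4-diacetoxylation of a conjugated diene: acetate adds anti to diene-bound divalent palladium and, with chloride on the metal, the second acetate also attacks the π-allyl complex from outside, so both acetates end up cis and the product is meso.

Step 2
Reactants: 2 cis-cyclohex-2-ene-1,4-diyl diacetate; 3 dimethyl malonate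
Product: 4 dimethyl 2-[(1R,4S)-4-acetoxycyclohex-2-en-1-yl]propanedioate (cis)
Conditions: Pd2(dba)3·CHCl3 (2.5 mol%), (S,S)-N,N'-(cyclohexane-1,2-diyl)bis[2-(diphenylphosphino)benzamide] (7.5 mol%), Cs2CO3, CH2Cl2, 0 °C to rt
Reagents that add atoms: dimethyl malonate 3, COC(=O)CC(=O)OC
Why: Tsuji–Trost asymmetric allylic alkylation used as a meso desymmetrisation: the chiral zerovalent palladium complex ionises one enantiotopic acetate with inversion and malonate attacks the allyl terminus remote from the surviving acetate, again anti to the metal, so the C5 stereocentre is set by the ligand and the malonate ends up cis to the remaining acetate (net retention).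

Step 3
Reactants: 4 cis acetoxy malonate
Product: 5 dimethyl 2-[(1R)-cyclohexa-2,4-dien-1-yl]propanedioate
Conditions: Pd(PPh3)4 (5 mol%), Et3N, 1,4-dioxane, reflux
Reagents that add atoms: none
Why: Palladium-catalysed elimination of acetic acid from an allylic acetate (Tsuji–Trost elimination): zerovalent palladium ionises the C2 acetate and loss of a hydrogen from C1 of the π-allyl complex gives the conjugated diene, while C5 is not touched.

Step 4
Reactants: 5 diene malonate
Product: 6 methyl 2-[(1S)-cyclohexa-2,4-dien-1-yl]acetate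
Conditions: LiCl, H2O, DMSO, 140 °C
Reagents that add atoms: none
Why: Krapcho dealkoxycarbonylation: chloride demethylates one ester, the carboxylate loses CO2 and the ester enolate is protonated by water; C5 is not α to a carbonyl and cannot epimerise (the descriptor changes only because the side arm drops in CIP rank).

Step 5
Reactants: 6 diene methyl ester
Product: 7 2-[(1S)-cyclohexa-2,4-dien-1-yl]acetic acid
Conditions: LiOH, THF/H2O, rt; then 1 M HCl
Reagents that add atoms: lithium hydroxide, [Li+].[OH-]
Why: Ester saponification by acyl–oxygen cleavage under conditions too mild to move the diene, giving the free carboxylic acid needed as the internal nucleophile.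

Step 6
Reactants: 7 2-[(1S)-cyclohexa-2,4-dien-1-yl]acetic acid
Product: 8 (3aS,5S,7aR)-5-acetoxy-3a,4,5,7a-tetrahydro-1-benzofuran-2(3H)-one (all-cis; lactone oxygen on C4 and acetate on C1)
Conditions: Pd(OAc)2 (5 mol%), LiCl (0.2 equiv), LiOAc, p-benzoquinone (2 equiv), acetone/AcOH 4:1, rt
Reagents that add atoms: acetic acid, CC(=O)O
Why: Divalent palladium binds the diene of 7 on the face opposite the acetic acid arm and the carboxylate oxygen adds to C4 anti to the metal (intramolecular trans-oxypalladation), leaving a π-allyl palladium complex across C3, C2 and C1; acetate, kept off the metal by chloride, then attacks C1 from outside and anti to palladium, zerovalent palladium is released and p-benzoquinone returns it to the divalent state. The closest known reaction type is the palladium-catalysed 1,4-acetoxylactonisation of cyclohexa-2,4-dienylacetic acids, the tethered form of the diene 1,4-diacetoxylation of step 1. The single ring that closes is the γ-lactone, by a 5-exo-trig attack of oxygen on C4. The new C4 stereocentre is controlled by C5 through the two-atom tether, which can only bridge a cis ring fusion, and the new C1 stereocentre by the anti attack of external acetate on the π-allyl complex, which places it cis to the lactone oxygen (this centre is erased when C1 becomes the ketone). The selectivities needed are cis oxygen delivery to C4 and 1,4- over 1,2-addition: the tether secures the first, and the second follows because the C3 allyl terminus is flanked by the new C–O bond and the ring fusion, so acetate goes to the open C1 terminus and the alkene stays at C2=C3.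

Step 7
Reactants: 8 acetoxy lactone
Product: 9 (3aS,5S,7aR)-5-hydroxy-3a,4,5,7a-tetrahydro-1-benzofuran-2(3H)-one
Conditions: K2CO3 (cat.), MeOH, 0 °C; then Amberlyst 15 (H+ form)
Reagents that add atoms: none
Why: Base-catalysed transesterification removes the secondary acetate as methyl acetate, and any methanol-opened γ-hydroxy ester re-closes to the cis-fused γ-lactone on acidification.

Step 8
Reactants: 9 hydroxy lactone
Product: 10 (3aS,5S,7aR)-5-(triethylsilyloxy)-3a,4,5,7a-tetrahydro-1-benzofuran-2(3H)-one
Conditions: TESCl, imidazole, CH2Cl2, 0 °C to rt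
Reagents that add atoms: chlorotriethylsilane, CC[Si](Cl)(CC)CC
Why: Silylation of the unhindered secondary allylic C1 alcohol gives a group that survives hydride and carbanion chemistry and can later be removed in the presence of a tert-butyldimethylsilyl ether.

Step 9
Reactants: 10 silyloxy lactone
Product: 11 (3aS,5S,7aR)-5-(triethylsilyloxy)-2,3,3a,4,5,7a-hexahydro-1-benzofuran-2-ol (lactol; both epimers at the hemiacetal carbon)
Conditions: i-Bu2AlH (1.1 equiv), CH2Cl2, –78 °C; aq. potassium sodium tartrate
Reagents that add atoms: none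
Why: Partial reduction of a lactone with i-Bu2AlH at low temperature stops at the aluminium hemiacetal, which gives the lactol on work-up; the hemiacetal centre is uncontrolled and irrelevant.

Step 10
Reactants: 11 lactol; 12 ethyl 2-(triphenylphosphoranylidene)propanoate
Product: 13 ethyl (2E)-4-[(1R,2R,5S)-2-hydroxy-5-(triethylsilyloxy)cyclohex-3-en-1-yl]-2-methylbut-2-enoate
Conditions: 12, toluene, 80 °C
Reagents that add atoms: ethyl 2-(triphenylphosphoranylidene)propanoate 12, CCOC(=O)C(C)=P(c1ccccc1)(c1ccccc1)c1ccccc1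
Why: Wittig olefination of the open hydroxy-aldehyde tautomer of the lactol with a stabilised, α-methylated ylide, which should give the trisubstituted alkene with the ester trans to the ring CH2 (E) and frees the C4 hydroxyl.

Step 11
Reactants: 13 hydroxy enoate
Product: 14 ethyl (2E)-4-[(1R,2R,5S)-2-(tert-butyldimethylsilyloxy)-5-(triethylsilyloxy)cyclohex-3-en-1-yl]-2-methylbut-2-enoate
Conditions: TBSOTf, 2,6-lutidine, CH2Cl2, –78 to 0 °C
Reagents that add atoms: tert-butyldimethylsilyl trifluoromethanesulfonate, CC(C)(C)[Si](C)(C)OS(=O)(=O)C(F)(F)F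
Why: Silylation of the hindered C4 alcohol with the silyl triflate blocks oxa-Michael closure onto the enoate and gives the more robust of the two silyl ethers at the position that must stay protected to the end.

Step 12
Reactants: 14 bis-silylated enoate
Product: 15 (2E)-4-[(1R,2R,5S)-2-(tert-butyldimethylsilyloxy)-5-(triethylsilyloxy)cyclohex-3-en-1-yl]-2-methylbut-2-en-1-ol
Conditions: i-Bu2AlH (2.5 equiv), CH2Cl2, –78 °C; aq. potassium sodium tartrate
Reagents that add atoms: none
Why: 1,2-Reduction of an α,β-unsaturated ester with i-Bu2AlH gives the primary allylic alcohol without touching the alkene geometry or the silyl ethers.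

Step 13
Reactants: 15 allylic alcohol
Product: 17 (2E)-1-bromo-4-[(1R,2R,5S)-2-(tert-butyldimethylsilyloxy)-5-(triethylsilyloxy)cyclohex-3-en-1-yl]-2-methylbut-2-ene, via allylic mesylate 16 (not isolated)
Conditions: MsCl, Et3N, THF, –40 °C; then LiBr, THF, 0 °C
Reagents that add atoms: lithium bromide, [Li+].[Br-]; methanesulfonyl chloride, CS(=O)(=O)Cl (its atoms stay in 16 only)
Why: Mesylation of the primary allylic alcohol followed by SN2 displacement with bromide (Finkelstein-type) avoids acid, so both silyl ethers and the E-alkene should be preserved.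

Step 14
Reactants: 18 (2E,6E)-farnesol
Product: 19 (2E,6E)-farnesyl bromide
Conditions: PBr3, Et2O, –10 to 0 °C
Reagents that add atoms: phosphorus tribromide, BrP(Br)Br
Why: Bromination of a primary allylic alcohol through its phosphite ester by SN2 displacement, a standard entry to prenyl bromides with retention of alkene geometry.

Step 15
Reactants: 19 farnesyl bromide
Product: 20 (2E,6E)-farnesyl phenyl sulfone
Conditions: PhSO2Na, DMF, rt
Reagents that add atoms: sodium benzenesulfinate, [Na+].[O-]S(=O)c1ccccc1
Why: S-Alkylation of the sulfinate anion by SN2 at the primary allylic carbon gives the allylic sulfone without allylic transposition.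

Step 16
Reactants: 17 allylic bromide; 20 farnesyl phenyl sulfone
Product: 22 5'-(phenylsulfonyl) tetraprenyl bis-silyl ether (both epimers at the sulfonyl carbon), via lithiated farnesyl phenyl sulfone 21 (not isolated)
Conditions: 20, n-BuLi, THF, –78 °C; then 17, –78 to –20 °C
Reagents that add atoms: farnesyl phenyl sulfone 20, O=S(=O)(C/C=C(\C)CC/C=C(\C)CCC=C(C)C)c1ccccc1; n-butyllithium, [Li]CCCC (lithium stays in 21 only)
Why: Alkylation of an α-sulfonyl allyl carbanion with a primary allylic bromide (Julia-type sulfone alkylation) forms the C4'–C5' bond at the α-carbon; the new sulfonyl-bearing stereocentre is uncontrolled and removed in the next step.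

Step 17
Reactants: 22 coupled allylic sulfone
Product: 23 triethyl{[(1S,4R,5R)-4-(tert-butyldimethylsilyloxy)-5-[(2E,6E,10E)-3,7,11,15-tetramethylhexadeca-2,6,10,14-tetraen-1-yl]cyclohex-2-en-1-yl]oxy}silane
Conditions: Pd(dppf)Cl2 (5 mol%), LiBHEt3, THF, 0 °C
Reagents that add atoms: none
Why: Palladium-catalysed reductive desulfonylation of an allylic sulfone: zerovalent palladium ionises the C–S bond to a π-allyl complex and hydride is delivered to the less substituted terminus, which keeps the 6',7'-alkene trisubstituted and E.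

Step 18
Reactants: 23 bis-silyl ether
Product: 24 (1S,4R,5R)-4-(tert-butyldimethylsilyloxy)-5-[(2E,6E,10E)-3,7,11,15-tetramethylhexadeca-2,6,10,14-tetraen-1-yl]cyclohex-2-en-1-ol
Conditions: PPTS (cat.), MeOH/CH2Cl2, 0 °C
Reagents that add atoms: none
Why: Acid-catalysed methanolysis removes the triethylsilyl ether far faster than the bulkier tert-butyldimethylsilyl ether on the more hindered C4 oxygen, so only the C1 alcohol is freed.

Step 19
Reactants: 24 C1 allylic alcohol
Product: 25 (4R,5R)-4-(tert-butyldimethylsilyloxy)-5-[(2E,6E,10E)-3,7,11,15-tetramethylhexadeca-2,6,10,14-tetraen-1-yl]cyclohex-2-en-1-one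
Conditions: MnO2, CH2Cl2, rt
Reagents that add atoms: none
Why: MnO2 oxidation of a secondary allylic alcohol gives the enone under neutral conditions and removes the transient C1 stereocentre.

Step 20
Reactants: 25 enone
Product: 26 (4R,5R)-4-(tert-butyldimethylsilyloxy)-2-iodo-5-[(2E,6E,10E)-3,7,11,15-tetramethylhexadeca-2,6,10,14-tetraen-1-yl]cyclohex-2-en-1-one
Conditions: I2, pyridine, CH2Cl2, 0 °C to rt, dark
Reagents that add atoms: iodine, II
Why: α-Iodination of a cyclic enone by conjugate addition of pyridine, iodination of the enolate and elimination (a Baylis–Hillman-type addition–elimination), which is selective for the electron-poor enone over the isolated chain alkenes.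

Step 21
Reactants: 26 2-iodoenone; 27 methyl bromoacetate
Product: 29 methyl 2-[(3R,4R)-3-(tert-butyldimethylsilyloxy)-6-oxo-4-[(2E,6E,10E)-3,7,11,15-tetramethylhexadeca-2,6,10,14-tetraen-1-yl]cyclohex-1-en-1-yl]acetate, via bromo(2-methoxy-2-oxoethyl)zinc 28 (not isolated)
Conditions: 27, Zn dust (TMSCl-activated), THF, rt; then 26, Pd(PPh3)4 (10 mol%), THF/DMPU, rt to 40 °C
Reagents that add atoms: methyl bromoacetate 27, COC(=O)CBr; zinc, [Zn] (stays in 28 only)
Why: Negishi-type cross-coupling of a Reformatsky reagent with an alkenyl iodide: oxidative addition of the C2–I bond to zerovalent palladium, transmetalation from zinc and reductive elimination should form the C2–CH2 bond faster than the zinc enolate adds to the hindered enone carbonyl.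

Step 22
Reactants: 29 silyl-protected coupling product
Product: 30 methyl 2-[(3R,4R)-3-hydroxy-6-oxo-4-[(2E,6E,10E)-3,7,11,15-tetramethylhexadeca-2,6,10,14-tetraen-1-yl]cyclohex-1-en-1-yl]acetate (target)
Conditions: HF·pyridine, pyridine, THF, 0 °C to rt
Reagents that add atoms: none
Why: Fluoride-mediated cleavage of the silyl ether under buffered, weakly acidic conditions frees the C4 alcohol without the base that could dehydrate the γ-hydroxy enone or move the C2=C3 alkene toward the ester.

Compound list
1 | cyclohexa-1,3-diene | C1=CC=CCC1 | starting material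
2 | (1R,4S)-cyclohex-2-ene-1,4-diyl diacetate (cis, meso) | CC(=O)O[C@H]1C=C[C@@H](OC(C)=O)CC1 | intermediate
3 | dimethyl malonate | COC(=O)CC(=O)OC | starting material
4 | dimethyl 2-[(1R,4S)-4-acetoxycyclohex-2-en-1-yl]propanedioate (cis) | COC(=O)C(C(=O)OC)[C@H]1C=C[C@@H](OC(C)=O)CC1 | intermediate
5 | dimethyl 2-[(1R)-cyclohexa-2,4-dien-1-yl]propanedioate | C1=CC=CC[C@H]1C(C(=O)OC)C(=O)OC | intermediate
6 | methyl 2-[(1S)-cyclohexa-2,4-dien-1-yl]acetate (same spatial arrangement as 5) | C1=CC=CC[C@H]1CC(=O)OC | intermediate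
7 | 2-[(1S)-cyclohexa-2,4-dien-1-yl]acetic acid | C1=CC=CC[C@H]1CC(=O)O | intermediate
8 | (3aS,5S,7aR)-5-acetoxy-3a,4,5,7a-tetrahydro-1-benzofuran-2(3H)-one (cis-fused, acetate cis to the lactone oxygen) | C1=C[C@H](OC(=O)C2)[C@H]2C[C@@H]1OC(C)=O | intermediate
9 | (3aS,5S,7aR)-5-hydroxy-3a,4,5,7a-tetrahydro-1-benzofuran-2(3H)-one | C1=C[C@H](OC(=O)C2)[C@H]2C[C@@H]1O | intermediate
10 | (3aS,5S,7aR)-5-(triethylsilyloxy)-3a,4,5,7a-tetrahydro-1-benzofuran-2(3H)-one | C1=C[C@H](OC(=O)C2)[C@H]2C[C@@H]1O[Si](CC)(CC)CC | intermediate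
11 | (3aS,5S,7aR)-5-(triethylsilyloxy)-2,3,3a,4,5,7a-hexahydro-1-benzofuran-2-ol (both epimers at C2) | C1=C[C@H](OC(O)C2)[C@H]2C[C@@H]1O[Si](CC)(CC)CC | intermediate
12 | ethyl 2-(triphenylphosphoranylidene)propanoate | CCOC(=O)C(C)=P(c1ccccc1)(c1ccccc1)c1ccccc1 | starting material
13 | ethyl (2E)-4-[(1R,2R,5S)-2-hydroxy-5-(triethylsilyloxy)cyclohex-3-en-1-yl]-2-methylbut-2-enoate | C1=C[C@H](O)[C@H](C/C=C(\C)C(=O)OCC)C[C@@H]1O[Si](CC)(CC)CC | intermediate
14 | ethyl (2E)-4-[(1R,2R,5S)-2-(tert-butyldimethylsilyloxy)-5-(triethylsilyloxy)cyclohex-3-en-1-yl]-2-methylbut-2-enoate | C1=C[C@H](O[Si](C)(C)C(C)(C)C)[C@H](C/C=C(\C)C(=O)OCC)C[C@@H]1O[Si](CC)(CC)CC | intermediate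
15 | (2E)-4-[(1R,2R,5S)-2-(tert-butyldimethylsilyloxy)-5-(triethylsilyloxy)cyclohex-3-en-1-yl]-2-methylbut-2-en-1-ol | C1=C[C@H](O[Si](C)(C)C(C)(C)C)[C@H](C/C=C(\C)CO)C[C@@H]1O[Si](CC)(CC)CC | intermediate
16 | (2E)-4-[(1R,2R,5S)-2-(tert-butyldimethylsilyloxy)-5-(triethylsilyloxy)cyclohex-3-en-1-yl]-2-methylbut-2-en-1-yl methanesulfonate | C1=C[C@H](O[Si](C)(C)C(C)(C)C)[C@H](C/C=C(\C)COS(C)(=O)=O)C[C@@H]1O[Si](CC)(CC)CC | intermediate (not isolated)
17 | (2E)-1-bromo-4-[(1R,2R,5S)-2-(tert-butyldimethylsilyloxy)-5-(triethylsilyloxy)cyclohex-3-en-1-yl]-2-methylbut-2-ene | C1=C[C@H](O[Si](C)(C)C(C)(C)C)[C@H](C/C=C(\C)CBr)C[C@@H]1O[Si](CC)(CC)CC | intermediate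
18 | (2E,6E)-farnesol | OC/C=C(\C)CC/C=C(\C)CCC=C(C)C | starting material
19 | (2E,6E)-1-bromo-3,7,11-trimethyldodeca-2,6,10-triene (farnesyl bromide) | BrC/C=C(\C)CC/C=C(\C)CCC=C(C)C | intermediate
20 | {[(2E,6E)-3,7,11-trimethyldodeca-2,6,10-trien-1-yl]sulfonyl}benzene (farnesyl phenyl sulfone) | O=S(=O)(C/C=C(\C)CC/C=C(\C)CCC=C(C)C)c1ccccc1 | intermediate
21 | [(2E,6E)-3,7,11-trimethyl-1-(phenylsulfonyl)dodeca-2,6,10-trien-1-yl]lithium | [Li]C(/C=C(\C)CC/C=C(\C)CCC=C(C)C)S(=O)(=O)c1ccccc1 | intermediate (not isolated)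
22 | (2E,6E,10E)-1-[(1R,2R,5S)-2-(tert-butyldimethylsilyloxy)-5-(triethylsilyloxy)cyclohex-3-en-1-yl]-3,7,11,15-tetramethyl-5-(phenylsulfonyl)hexadeca-2,6,10,14-tetraene (both epimers at C5') | C1=C[C@H](O[Si](C)(C)C(C)(C)C)[C@H](C/C=C(\C)CC(S(=O)(=O)c2ccccc2)/C=C(\C)CC/C=C(\C)CCC=C(C)C)C[C@@H]1O[Si](CC)(CC)CC | intermediate
23 | triethyl{[(1S,4R,5R)-4-(tert-butyldimethylsilyloxy)-5-[(2E,6E,10E)-3,7,11,15-tetramethylhexadeca-2,6,10,14-tetraen-1-yl]cyclohex-2-en-1-yl]oxy}silane | C1=C[C@H](O[Si](C)(C)C(C)(C)C)[C@H](C/C=C(\C)CC/C=C(\C)CC/C=C(\C)CCC=C(C)C)C[C@@H]1O[Si](CC)(CC)CC | intermediate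
24 | (1S,4R,5R)-4-(tert-butyldimethylsilyloxy)-5-[(2E,6E,10E)-3,7,11,15-tetramethylhexadeca-2,6,10,14-tetraen-1-yl]cyclohex-2-en-1-ol | C1=C[C@H](O[Si](C)(C)C(C)(C)C)[C@H](C/C=C(\C)CC/C=C(\C)CC/C=C(\C)CCC=C(C)C)C[C@@H]1O | intermediate
25 | (4R,5R)-4-(tert-butyldimethylsilyloxy)-5-[(2E,6E,10E)-3,7,11,15-tetramethylhexadeca-2,6,10,14-tetraen-1-yl]cyclohex-2-en-1-one | C1=C[C@H](O[Si](C)(C)C(C)(C)C)[C@H](C/C=C(\C)CC/C=C(\C)CC/C=C(\C)CCC=C(C)C)CC1=O | intermediate
26 | (4R,5R)-4-(tert-butyldimethylsilyloxy)-2-iodo-5-[(2E,6E,10E)-3,7,11,15-tetramethylhexadeca-2,6,10,14-tetraen-1-yl]cyclohex-2-en-1-one | IC1=C[C@H](O[Si](C)(C)C(C)(C)C)[C@H](C/C=C(\C)CC/C=C(\C)CC/C=C(\C)CCC=C(C)C)CC1=O | intermediate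
27 | methyl bromoacetate | COC(=O)CBr | starting material
28 | bromo(2-methoxy-2-oxoethyl)zinc | COC(=O)C[Zn]Br | intermediate (not isolated)
29 | methyl 2-[(3R,4R)-3-(tert-butyldimethylsilyloxy)-6-oxo-4-[(2E,6E,10E)-3,7,11,15-tetramethylhexadeca-2,6,10,14-tetraen-1-yl]cyclohex-1-en-1-yl]acetate | COC(=O)CC1=C[C@H](O[Si](C)(C)C(C)(C)C)[C@H](C/C=C(\C)CC/C=C(\C)CC/C=C(\C)CCC=C(C)C)CC1=O | intermediate
30 | methyl 2-[(3R,4R)-3-hydroxy-6-oxo-4-[(2E,6E,10E)-3,7,11,15-tetramethylhexadeca-2,6,10,14-tetraen-1-yl]cyclohex-1-en-1-yl]acetate | COC(=O)CC1=C[C@H](O)[C@H](C/C=C(\C)CC/C=C(\C)CC/C=C(\C)CCC=C(C)C)CC1=O | target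

Total step count: 22. Longest linear sequence: 20 steps (steps 1–13 and 16–22, from cyclohexa-1,3-diene); steps 14 and 15 prepare the sulfone.

Steps most likely to fail

Step 3 (elimination to the diene). The π-allyl palladium intermediate may lose the hydrogen on C5 instead of one on C1, a palladium hydride may walk the diene into conjugation with the malonate, or the malonate C–H may capture the allyl unit; each of these erases or consumes the C5 centre. Fallback with a different elimination mechanism: setting out from 4, methanolysis of the acetate (K2CO3, MeOH) would give dimethyl 2-[(1R,4S)-4-hydroxycyclohex-2-en-1-yl]propanedioate F1, and thermal syn-dehydration of F1 with the Burgess reagent (toluene, 60 °C), whose only β-hydrogens sit on C1, comes back to the route at 5.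

Step 21 (zinc enolate coupling). The Reformatsky reagent may add to the ketone carbonyl in the ordinary uncatalysed way, or the iodide may be reduced off before transmetalation. Fallback that brings in the two carbons as a masked aldehyde: setting out from 26, Stille coupling with (Z)-tributyl(2-ethoxyethenyl)stannane (Pd(PPh3)4, CuI, DMF) would give (4R,5R)-4-(tert-butyldimethylsilyloxy)-2-[(Z)-2-ethoxyethenyl]-5-[(2E,6E,10E)-3,7,11,15-tetramethylhexadeca-2,6,10,14-tetraen-1-yl]cyclohex-2-en-1-one F2. Mild hydrolysis of the enol ether (aq. oxalic acid, THF) would give 2-[(3R,4R)-3-(tert-butyldimethylsilyloxy)-6-oxo-4-[(2E,6E,10E)-3,7,11,15-tetramethylhexadeca-2,6,10,14-tetraen-1-yl]cyclohex-1-en-1-yl]acetaldehyde F3. Pinnick oxidation (NaClO2, NaH2PO4, 2-methylbut-2-ene, t-BuOH/H2O) would give the corresponding acetic acid F4, and methylation with TMSCHN2 in MeOH/toluene comes back to the route at 29.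

Step 2 (desymmetrising alkylation). The catalyst may discriminate poorly between the two enantiotopic acetates, which ionise more slowly than the benzoates or carbonates usually used, or the product may ionise a second time and be alkylated twice. Fallback that moves the enantio-determining event to an enzyme: setting out from 2, hydrolase-mediated cleavage of the acetate on the (R)-configured carbon (lipase or esterase screened for that sense) would give (1S,4R)-4-hydroxycyclohex-2-en-1-yl acetate F5. Methyl chloroformate and pyridine would convert it into (1S,4R)-4-[(methoxycarbonyl)oxy]cyclohex-2-en-1-yl acetate F6. Substitution with dimethyl malonate 3 under neutral conditions (Pd(PPh3)4, THF), where the carbonate ionises in preference to the acetate and is replaced with net retention, comes back to the route at 4.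

Further compounds
F1 | step 3 | dimethyl 2-[(1R,4S)-4-hydroxycyclohex-2-en-1-yl]propanedioate | COC(=O)C(C(=O)OC)[C@H]1C=C[C@@H](O)CC1
F2 | step 21 | (4R,5R)-4-(tert-butyldimethylsilyloxy)-2-[(Z)-2-ethoxyethenyl]-5-[(2E,6E,10E)-3,7,11,15-tetramethylhexadeca-2,6,10,14-tetraen-1-yl]cyclohex-2-en-1-one | CCO/C=C\C1=C[C@H](O[Si](C)(C)C(C)(C)C)[C@H](C/C=C(\C)CC/C=C(\C)CC/C=C(\C)CCC=C(C)C)CC1=O
F3 | step 21 | 2-[(3R,4R)-3-(tert-butyldimethylsilyloxy)-6-oxo-4-[(2E,6E,10E)-3,7,11,15-tetramethylhexadeca-2,6,10,14-tetraen-1-yl]cyclohex-1-en-1-yl]acetaldehyde | O=CCC1=C[C@H](O[Si](C)(C)C(C)(C)C)[C@H](C/C=C(\C)CC/C=C(\C)CC/C=C(\C)CCC=C(C)C)CC1=O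
F4 | step 21 | 2-[(3R,4R)-3-(tert-butyldimethylsilyloxy)-6-oxo-4-[(2E,6E,10E)-3,7,11,15-tetramethylhexadeca-2,6,10,14-tetraen-1-yl]cyclohex-1-en-1-yl]acetic acid | OC(=O)CC1=C[C@H](O[Si](C)(C)C(C)(C)C)[C@H](C/C=C(\C)CC/C=C(\C)CC/C=C(\C)CCC=C(C)C)CC1=O
F5 | step 2 | (1S,4R)-4-hydroxycyclohex-2-en-1-yl acetate | O[C@H]1C=C[C@@H](OC(C)=O)CC1
F6 | step 2 | (1S,4R)-4-[(methoxycarbonyl)oxy]cyclohex-2-en-1-yl acetate | COC(=O)O[C@H]1C=C[C@@H](OC(C)=O)CC1
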